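(Readings and results are calculated on assumed constants; noise was put on by code.)

I watched the peak.

| setting | Sunday's | Saturday's | flask |
|---|---|---|---|
| X | 0.40 M | 0.40 M | 0.40 M |
| L | 1.8 equiv | 1.2 equiv | 1.80 equiv |
| remark | the very flask that is asked about, followed so far | run made earlier |  |
| time |  |  | 20 min |

| run | time / min | D / % |
|---|---|---|
| Sunday's | 1.00 | 13.8 |
| Sunday's | 1.33 | 17.9 |
| Sunday's | 1.50 | 19.3 |
| Sunday's | 2.50 | 26.6 |
| Sunday's | 3.00 | 27.1 |
| Sunday's | 4.00 | 27.8 |
| Saturday's | 1.00 | 7.0 |
| Saturday's | 2.00 | 13.4 |
| Saturday's | 3.00 | 18.1 |
| Saturday's | 6.00 | 18.1 |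
| Saturday's | 10.0 | 13.9 |
| Saturday's | 20.0 | 7.9 |

(readings scatter by 0.5 percentage points)



- time, not beyond 20 min, at which the flask holds most D
- the amount of D, in percent of the X charged, at that time
- earliest time at which at least nineteen twentieths of that best amount are there, in min
- latest time at which they still are, in min

D rose in both runs and fell again in Saturday's, so I treated it as an intermediate, whose peak is the crossing at which loss overtakes formation. I wanted the height of that crossing, and I reckoned it in two ways, each dividing the D reached by the equivalents of L charged. Saturday's run stood at 18.1% at both 3.00 min and 6.00 min, though its peak may hide between those times, and that gave 15.1% of the X charged per equivalent. Sunday's run, on the flask itself, had flattened to 27.8% at 4.00 min, its last step of 0.7 percentage points being close to the scatter, and that gave 15.4%. The two runs held different charges of L, so their agreement was a real check: they differed by 0.30 points, less than the scatter of one Saturday reading divided by that run's equivalents, 0.42 points. I therefore took their mean, 15.3% per equivalent, as the peak yield per equivalent at 0.40 M of X, and for the 1.80 equiv of this flask it promised 27.5%.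

The forecast, holding that “the total seems to scale with L”, put 28.3% (range 27.5% to 29.8%) at 4.8 min (range 3.8 min to 6.5 min), with the asked level held from 2.8 min to 6.8 min. Its best stood higher than my 27.5%.

The simulation gave 27.6% at 3.83 min, with the asked level held from 2.62 min to 5.72 min.

    X + L ⇌ Z + G (K = 0.310, k = 0.0163 M⁻¹ s⁻¹)
    D + L ⇌ Z + Q (K = 4.70, k = 0.00206 M⁻¹ s⁻¹)
    G + L ⇌ Z + D (K = 23.0, k = 0.0266 M⁻¹ s⁻¹)
    X + D → E (k = 0.0119 M⁻¹ s⁻¹)

Divided by its 1.80 equiv, the peak of this flask came to 15.3% per equivalent, beside my 15.3%, and it came earlier than the forecast's time. On the neighbouring flask, the same recipe with 3.10 equiv of L, the same measure promised 47.3%. That flask gave 42.4%, less than promised, which is 13.7% per equivalent.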